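## The problem

The target is a germacranolide. Its ten-membered carbocycle holds two trisubstituted alkenes that are both cis with respect to the ring (C2 and C9 on one side of C1=C10, C3 and C6 on one side of C4=C5). C10 carries the C14 aldehyde, C4 carries the C15 hydroxymethyl, and an α-methylene γ-lactone (C11=C13, C12) is trans-fused across C6–C7. Four contiguous stereocentres (6R,7S,8S,9S) sit on the C6–C9 edge, and O8 bears an (S)-2-methylbutanoate with its own stereocentre while O9 bears an acetate. C8 can come from the chiral pool, but the C7 side chain must be anti to O8 along the C6–C9 chain, which is the opposite of what cuprate addition to a glyceraldehyde-derived enoate delivers. Once C7 is set it can direct C6, since Felkin–Anh and 1,3-induction from O8 point the same way; C9 has no open-chain director in its favour and must be set in the ring or corrected. Three secondary oxygens (O6, O8, O9) need three different acyl groups, and O6 and O8 are both γ to C12, so the lactone must be closed before O8 is freed. The two primary allylic oxygens (C14, C15) end at different oxidation levels. The exocyclic methylene lactone (Michael acceptor, hydride-sensitive, base-isomerisable), the 2-formyl allylic acetate (SN2' loss of acetate), the vicinal esters (acyl migration) and the epimerisable ester α-carbon rule out strong base, strong nucleophiles and hydride reagents late in the route. The feature that opens the key step is C4=C5: H on C5, C6 cis to C3 and C15 trans to C6 is the pattern left by syn addition of an aldehyde carbon (C6) and an alkyl group (C3) across the triple bond of a propargyl ether HC5≡C4–C15H2OR, with the C6 carbinol formed in the same event.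

## Retrosynthesis

Germacrane numbering is used for all intermediates.

**End game (29 back to 26).** No skeletal bond is cut. Target 29 is the C15 alcohol of silyl ether 28, 28 is the C9 acetate of hydroxy enal 27, and 27 comes from macrocyclic diol 26 by oxidation of the primary allylic C14 alcohol only. Keeping C15 as a TIPS ether to the last step and C14 as a free alcohol until after ring closure differentiates the two allylic CH2O groups without further protecting groups. The forward steps must oxidise a primary allylic alcohol beside a secondary one and acetylate without touching the enal.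

**Ring opening at C9–C10 (26 back to 25).** The ten-membered ring is cut between the C9 carbinol and C10, giving the open-chain (Z)-alkenyl iodide/aldehyde 25. Closing at C1=C10 by metathesis would have to form a trisubstituted alkene in a medium ring beside a competing methylene lactone. C3–C4 and C5–C6 are reserved for the fragment union. An alkenyl iodide fixes the C1=C10 geometry before closure, and the chromium-mediated addition transfers it with retention. The forward reaction has to close a ten-membered ring at high dilution and attack the Si face of the aldehyde.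

**Alkenyl iodide and C8/C9 groups (25 back to 17).** The iodide needs iodine on C10 cis to C2, which is anti addition of H and I across C1≡C10 with iodine next to C14. Hydroxyl-directed trans-hydrostannation of propargylic alcohol 23 (from PMB ether 22) followed by tin–iodine exchange gives exactly this. The C9 aldehyde and the C8 ester come from the terminal diol 18 through the primary TES ether 19 and its (S)-2-methylbutanoate 21, which is oxidised directly to 22. Diol 18 is the deprotected acetonide 17. The acid side chain 20 is put on as soon as O8 is free, so it acts as its own protecting group.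

**Methylene and lactone (17 back to 13).** The C11=C13 bond is cut to lactone 14, and the O6–C12 bond to γ-hydroxy ester 13. Methylenation is placed directly after lactonisation because 14 has no other enolisable carbonyl; later the ester and acetate would compete. The acetonide keeps O8 from competing for C12 while the lactone closes.

**Key disconnection (13 back to 6, 8 and 12).** C5–C6 and C3–C4 are cut together. This gives aldehyde 6 (C6–C9, C11, C12), the propargyl TIPS ether 8 (C5, C4, C15) and the alkylzinc iodide 12 (C3, C2, C1, C10, C14). Olefination routes to this alkene would have to place the ring carbons cis on a trisubstituted double bond; here the geometry follows from the mechanism. The zinc reagent carries C14 as a PMB propargyl ether, because C14 could not be added later through an acetylide beside the lactone, and an ester at C14 could not be reduced beside the lactone and two esters. The forward reaction must transfer the alkyl group and not hydride, react at the terminal alkyne, and give the Felkin epimer at C6.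

**Aldehyde 6 (back to 1).** The C6 aldehyde comes from ozonolysis of the propenyl group of ester 5. The C7–C11 bond of 5 is cut by a Johnson–Claisen transform to the (S,E)-allylic alcohol 3, via ketene acetal 4. Alcohol 3 comes from enone 2 and (R)-glyceraldehyde acetonide 1. Conjugate addition of a vinyl cuprate to the E-enoate from 1 was set aside, because addition anti to the C8–O bond gives the C7 epimer of 6. The Claisen route sets C7 by 1,3-chirality transfer from a carbinol centre chosen by the reduction catalyst, independent of the facial bias of the dioxolane.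

**Alkyne and zinc fragments (8 and 12 back to 7).** Both come from prop-2-yn-1-ol 7. Silylation gives 8. PMB protection gives 9, the lithium acetylide opens oxirane to give 10, and iodide 11 is converted to 12 by zinc insertion.

## Roads not taken

**Alternative 1:** Eschenmoser–Tanabe fragmentation. The cut is the C4–C9 bond of the lactone-fused epoxy decalone A1. Its C5 tosylhydrazone would fragment with loss of N2 and sulfinate to the cyclodec-4-yn-9-one A2, with the trans lactone and the C8 silyl ether in place. The merit is real: the ten-membered ring comes from a rigid six/six bicycle without a dilution-dependent closure, and C6, C7 and C8 are set on cyclohexane rings. On ring formation this road is better than the chosen plan, whose closure (step 19) is its weakest point. The weak points lie after the fragmentation. A2 lacks C14 and C15 and both alkenes. C15 and H would have to be added across the ring alkyne with control of regiochemistry next to a propargylic lactone oxygen that organocopper reagents tend to displace. The C9 ketone and C10 methylene would need a multi-step conversion to the C9 acetate, C1=C10 and the C14 aldehyde. The chosen plan sets against it that C14 and C15 arrive inside the fragments and that the C4=C5 geometry is fixed in the fragment union.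

**Alternative 2:** late palladium cyclocarbonylation. The cuts are O6–C12 and C11–C12 of the lactone. The C6-hydroxy C7-ethynyl macrocycle A3 would be carbonylated (PdCl2(PPh3)2, SnCl2, CO) through an alkoxycarbonyl palladium species and 5-exo-dig insertion to give A4, the C15 TBDPS ether of the target. The merit is that the methylene lactone is made in one step at the very end and is never carried; here this road is better, since the chosen plan carries the Michael acceptor through ten steps. The weak points are that A3 contains an allylic acetate and an allylic alcohol, both open to ionisation by zerovalent palladium under reducing, Lewis acidic conditions, and an enal. The road also leaves the whole problem of the ring, both alkenes and the C6–C9 stereocentres inside A3. The chosen plan sets against it an early, trivial lactonisation that also separates O6 from O8.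

**Alternative 3:** enolate [2,3]-Wittig ring contraction. The cut is C7–C8. The 13-membered α-allyloxy enone A5 would be deprotonated at C8 (LiN(SiMe3)2) and rearrange to the ten-membered α-hydroxy enone A6, forming C7–C8, the C11=C13 methylene and both stereocentres at once. It closes an easier 13-membered ring first and is more economical at C7/C8 than the chosen plan, which spends four steps on C7. Its weak points are competing γ-deprotonation of the enone, a transannular transition state that must set C7 and C8 in one of four ways, and a later C9 ketone reduction next to a free C8 hydroxyl, after which two secondary alcohols need different acyl groups. The chosen plan takes C8 from the chiral pool and C7 from a chair Claisen, and puts the C8 ester on before C9 exists as an alcohol. At C9 neither road is better, since both settle it on the formed ring.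

Key step: step 10

Remark on the chemistry: aldehyde 6 (epimerisable at C7) and zinc reagent 12 are used as crude solutions; if the zinc alkoxide formed in step 10 already closes partly onto the ester, that material is lactone 14 and is carried through step 11.

## Route

Step 1
Reactants: 1 (4R)-2,2-dimethyl-1,3-dioxolane-4-carbaldehyde
Product: 2 (3E)-4-[(4S)-2,2-dimethyl-1,3-dioxolan-4-yl]but-3-en-2-one
Conditions: Ph3P=CHC(O)CH3, CH2Cl2, rt
Reagents that add atoms: 1-(triphenylphosphoranylidene)propan-2-one, CC(=O)C=P(c1ccccc1)(c1ccccc1)c1ccccc1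
Why: Wittig olefination with a stabilised ylide gives the E-enone; the C8 centre is not enolisable under these neutral conditions.

Step 2
Reactants: 2 enone
Product: 3 (2S,3E)-4-[(4S)-2,2-dimethyl-1,3-dioxolan-4-yl]but-3-en-2-ol
Conditions: (R)-2-methyl-CBS-oxazaborolidine (20 mol %), catecholborane, PhMe, −78 °C
Reagents that add atoms: none
Why: Corey–Bakshi–Shibata reduction; with the alkenyl group as the large substituent the (R)-catalyst should deliver hydride to give the (S)-carbinol under reagent control, and catecholborane at low temperature avoids hydroboration of the alkene.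

Step 3
Reactants: 3 allylic alcohol
Product: 5 methyl (3S,4E)-3-[(4S)-2,2-dimethyl-1,3-dioxolan-4-yl]hex-4-enoate, via ketene acetal 4 (not isolated)
Conditions: MeC(OMe)3, EtCO2H (cat.), xylene, 135 °C, MeOH distilled off
Reagents that add atoms: trimethyl orthoacetate, CC(OC)(OC)OC
Why: Johnson–Claisen rearrangement through a chair transition state with the carbinol methyl equatorial; suprafacial transfer from the (S)-carbinol across the E-alkene places the new C7–C11 bond on the face that gives (3S)-5 with C11 anti to O8, and the new alkene is E.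

Step 4
Reactants: 5 hexenoate
Product: 6 methyl (3R)-3-[(4S)-2,2-dimethyl-1,3-dioxolan-4-yl]-4-oxobutanoate
Conditions: O3, CH2Cl2, −78 °C; PPh3, −78 °C to rt; used crude
Reagents that add atoms: ozone, [O-][O+]=O
Why: Ozonolysis with reductive work-up cleaves the only alkene to the C6 aldehyde; neutral, cold work-up avoids epimerisation at C7.

Step 5
Reactants: 7 prop-2-yn-1-ol
Product: 8 tri(propan-2-yl)(prop-2-yn-1-yloxy)silane
Conditions: i-Pr3SiCl, imidazole, CH2Cl2, 0 °C to rt
Reagents that add atoms: chlorotri(propan-2-yl)silane, CC(C)[Si](Cl)(C(C)C)C(C)C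
Why: Standard silylation of a primary alcohol; the bulky, weakly coordinating silyl ether disfavours β-alkoxy elimination in the nickel step and survives until the last step.

Step 6
Reactants: 7 prop-2-yn-1-ol
Product: 9 1-methoxy-4-[(prop-2-yn-1-yloxy)methyl]benzene
Conditions: NaH, THF, 0 °C; 4-MeOC6H4CH2Cl, Bu4NI (cat.), 0 °C to rt
Reagents that add atoms: 4-methoxybenzyl chloride, COc1ccc(CCl)cc1
Why: Williamson etherification; one equivalent of NaH deprotonates only the hydroxyl.

Step 7
Reactants: 9 PMB propargyl ether
Product: 10 5-[(4-methoxyphenyl)methoxy]pent-3-yn-1-ol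
Conditions: n-BuLi, THF, −78 °C; BF3·OEt2; oxirane, −78 °C
Reagents that add atoms: oxirane, C1CO1
Why: BF3-promoted opening of an epoxide by a lithium acetylide adds the C2–C3 unit in one step.

Step 8
Reactants: 10 homopropargylic alcohol
Product: 11 1-[(5-iodopent-2-yn-1-yloxy)methyl]-4-methoxybenzene
Conditions: I2, PPh3, imidazole, CH2Cl2, 0 °C to rt
Reagents that add atoms: iodine, II
Why: Appel-type iodination of a primary alcohol; neutral conditions leave the PMB ether and the alkyne alone.

Step 9
Reactants: 11 alkyl iodide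
Product: 12 {5-[(4-methoxyphenyl)methoxy]pent-3-yn-1-yl}zinc iodide (THF solution)
Conditions: Zn dust (activated with BrCH2CH2Br and Me3SiCl), LiCl, THF, 40 °C
Reagents that add atoms: zinc, [Zn]
Why: LiCl-mediated direct insertion of zinc into a primary alkyl iodide; the ether and internal alkyne are tolerated and the homopropargylic zinc has no β-leaving group.

Step 10
Reactants: 6 aldehyde; 8 propargyl TIPS ether; 12 alkylzinc iodide
Product: 13 methyl (3S,4R,5E)-3-[(4S)-2,2-dimethyl-1,3-dioxolan-4-yl]-4-hydroxy-11-[(4-methoxyphenyl)methoxy]-6-{[tri(propan-2-yl)silyloxy]methyl}undec-5-en-9-ynoate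
Conditions: Ni(cod)2 (15 mol %), 12 (3 equiv), THF, 0 °C; 6 and 8 (1.5 equiv) added slowly; aq NH4Cl
Reagents that add atoms: none
Why: Zerovalent nickel binds aldehyde 6 and the terminal alkyne 8 and undergoes oxidative cyclisation to an oxanickelacyclopentene in which C5–C6 is formed at the unsubstituted alkyne carbon and nickel sits on C4; zinc of 12 binds the alkoxide oxygen, the alkyl group passes to nickel, and reductive elimination forms C3–C4 where nickel was, so C3 and C6 end cis and the C15 silyloxymethyl trans to C6. The closest known reaction type is the nickel-catalysed alkylative three-component coupling of aldehydes, terminal alkynes and organozincs to trisubstituted allylic alcohols. No ring is closed. The new C6 centre is controlled by C7: in the Felkin–Anh arrangement the dioxolanyl group (C8) lies anti to the incoming alkenyl carbon with CH2CO2Me inside, and because the C7 side chain and O8 are anti, 1,3-induction from the β-oxygen points the same way, so the 6R epimer (O6 anti to O8) is expected to dominate. The step needs bond formation at the terminal alkyne carbon, syn addition, alkyl transfer in place of β-hydride transfer, and reaction of alkyne 8 in preference to the internal alkyne of 12; these rest on the steric bias of a monosubstituted alkyne, the metallacycle mechanism, the absence of phosphine ligands, and the excess and slow addition of the less hindered alkyne.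

Step 11
Reactants: 13 γ-hydroxy ester
Product: 14 (4S,5R)-4-[(4S)-2,2-dimethyl-1,3-dioxolan-4-yl]-5-[(1E)-7-[(4-methoxyphenyl)methoxy]-2-{[tri(propan-2-yl)silyloxy]methyl}hept-1-en-5-yn-1-yl]oxolan-2-one
Conditions: PPTS (cat.), PhMe, 60 °C
Reagents that add atoms: none
Why: Acid-catalysed γ-lactonisation with retention at C6 gives the trans-4,5-disubstituted lactone; O8 is held in the acetonide and cannot compete for C12, and any C6 epimer would appear as the cis-lactone and can be removed here.

Step 12
Reactants: 14 lactone
Product: 17 (4S,5R)-4-[(4S)-2,2-dimethyl-1,3-dioxolan-4-yl]-5-[(1E)-7-[(4-methoxyphenyl)methoxy]-2-{[tri(propan-2-yl)silyloxy]methyl}hept-1-en-5-yn-1-yl]-3-methylideneoxolan-2-one, via Mannich base 15 (not isolated), via ammonium iodide 16 (not isolated)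
Conditions: LDA, THF, −78 °C; Me2N=CH2 I, −78 °C to rt; MeI, MeOH, rt; aq NaHCO3, CH2Cl2
Reagents that add atoms: N,N-dimethylmethyleneiminium iodide (Eschenmoser's salt), C=[N+](C)C.[I-]
Why: Mannich aminomethylation of the lactone enolate, quaternisation and mild elimination is the standard α-methylenation; at this stage the lactone is the only enolisable carbonyl and C7 carries no β-leaving group.

Step 13
Reactants: 17 α-methylene lactone
Product: 18 (4R,5R)-4-[(1S)-1,2-dihydroxyethyl]-5-[(1E)-7-[(4-methoxyphenyl)methoxy]-2-{[tri(propan-2-yl)silyloxy]methyl}hept-1-en-5-yn-1-yl]-3-methylideneoxolan-2-one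
Conditions: AcOH/H2O 4:1, 40 °C
Reagents that add atoms: none
Why: Mild acid hydrolysis of a terminal acetonide; TIPS and PMB ethers and the methylene lactone are stable, and the trans 6,12-lactone is favoured over the cis lactone that O8 could form.

Step 14
Reactants: 18 diol
Product: 19 (4R,5R)-4-[(1S)-1-hydroxy-2-(triethylsilyloxy)ethyl]-5-[(1E)-7-[(4-methoxyphenyl)methoxy]-2-{[tri(propan-2-yl)silyloxy]methyl}hept-1-en-5-yn-1-yl]-3-methylideneoxolan-2-one
Conditions: Et3SiCl (1.05 equiv), imidazole, CH2Cl2, −78 to −40 °C
Reagents that add atoms: chlorotriethylsilane, CC[Si](Cl)(CC)CC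
Why: Selective silylation of the primary hydroxyl of a 1,2-diol at low temperature.

Step 15
Reactants: 19 C8 alcohol; 20 (2S)-2-methylbutanoic acid
Product: 21 (1S)-1-[(2R,3S)-2-[(1E)-7-[(4-methoxyphenyl)methoxy]-2-{[tri(propan-2-yl)silyloxy]methyl}hept-1-en-5-yn-1-yl]-4-methylidene-5-oxooxolan-3-yl]-2-(triethylsilyloxy)ethyl (2S)-2-methylbutanoate
Conditions: DCC, DMAP (cat.), CH2Cl2, 0 °C to rt
Reagents that add atoms: none
Why: Steglich esterification of the secondary alcohol; carbodiimide activation with catalytic DMAP at low temperature keeps the α-centre of the acid intact.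

Step 16
Reactants: 21 primary TES ether
Product: 22 (1S)-1-[(2R,3S)-2-[(1E)-7-[(4-methoxyphenyl)methoxy]-2-{[tri(propan-2-yl)silyloxy]methyl}hept-1-en-5-yn-1-yl]-4-methylidene-5-oxooxolan-3-yl]-2-oxoethyl (2S)-2-methylbutanoate
Conditions: (COCl)2, DMSO, CH2Cl2, −78 to −40 °C; Et3N, −78 to 0 °C
Reagents that add atoms: none
Why: Swern oxidation applied directly to a primary triethylsilyl ether: the chlorosulfonium salt cleaves the unhindered Si–O bond and the alkoxysulfonium ion collapses to the aldehyde on adding Et3N; the TIPS and PMB ethers are untouched.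

Step 17
Reactants: 22 PMB ether
Product: 23 (1S)-1-[(2R,3S)-2-[(1E)-7-hydroxy-2-{[tri(propan-2-yl)silyloxy]methyl}hept-1-en-5-yn-1-yl]-4-methylidene-5-oxooxolan-3-yl]-2-oxoethyl (2S)-2-methylbutanoate
Conditions: DDQ, CH2Cl2/pH 7 buffer, 0 °C
Reagents that add atoms: none
Why: Oxidative cleavage of the PMB ether under buffered conditions frees the propargylic hydroxyl needed to direct the next step; aldehyde, esters and silyl ether are inert to DDQ.

Step 18
Reactants: 23 propargylic alcohol
Product: 25 (1S)-1-[(2R,3S)-2-[(1E,5Z)-7-hydroxy-6-iodo-2-{[tri(propan-2-yl)silyloxy]methyl}hepta-1,5-dien-1-yl]-4-methylidene-5-oxooxolan-3-yl]-2-oxoethyl (2S)-2-methylbutanoate, via alkenylstannane 24 (not isolated)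
Conditions: Bu3SnH, [(C5Me5)RuCl]4 (2.5 mol %), CH2Cl2, rt; then I2, CH2Cl2, 0 °C
Reagents that add atoms: iodine, II
Why: Hydroxyl-directed ruthenium-catalysed trans-hydrostannation: hydrogen bonding of the propargylic OH to the chloride ligand delivers tin to the proximal carbon C10 and hydrogen to C1 on opposite faces, and tin–iodine exchange with retention gives the (Z)-2-iodoallylic alcohol with iodine cis to C2. The alkyne should react much faster than the conjugated methylene or the aldehyde.

Step 19
Reactants: 25 iodo aldehyde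
Product: 26 (1(10)Z,4E,6R,7S,8S,9S)-9,14-dihydroxy-8-[(2S)-2-methylbutanoyloxy]-15-[tri(propan-2-yl)silyloxy]germacra-1(10),4,11(13)-trien-12,6-olide
Conditions: CrCl2 (10 equiv), NiCl2 (2 mol % of Cr), DMSO/THF, rt, syringe-pump addition to 2 mM
Reagents that add atoms: none
Why: Nozaki–Hiyama–Kishi macrocyclisation: zerovalent nickel (from NiCl2 and CrCl2) inserts into the C10–I bond, transmetalation gives the alkenylchromium (trivalent chromium), and addition to the C9 aldehyde with retention turns the iodide geometry into the ring-cis C1=C10 alkene while tolerating lactone, esters and the free C14 hydroxyl. The C9 carbinol requires attack on the Si face of the aldehyde, which depends on the conformation of the forming ring (trans-lactone, cis C4=C5) and not on a reliable open-chain model; high dilution suppresses intermolecular coupling.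

Step 20
Reactants: 26 diol
Product: 27 (1(10)E,4E,6R,7S,8S,9S)-9-hydroxy-8-[(2S)-2-methylbutanoyloxy]-14-oxo-15-[tri(propan-2-yl)silyloxy]germacra-1(10),4,11(13)-trien-12,6-olide
Conditions: TEMPO (cat.), PhI(OAc)2, CH2Cl2, rt
Reagents that add atoms: none
Why: Oxoammonium oxidation is much faster for the primary allylic C14 alcohol than for the hindered secondary C9 alcohol and stops at the aldehyde; a 1,3-diol cannot lactonise.

Step 21
Reactants: 27 hydroxy enal
Product: 28 (1(10)E,4E,6R,7S,8S,9S)-9-acetoxy-8-[(2S)-2-methylbutanoyloxy]-14-oxo-15-[tri(propan-2-yl)silyloxy]germacra-1(10),4,11(13)-trien-12,6-olide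
Conditions: Ac2O, pyridine, DMAP (cat.), CH2Cl2, 0 °C
Reagents that add atoms: acetic anhydride, CC(=O)OC(C)=O
Why: Acetylation of the only free hydroxyl with retention at C9; low temperature and little DMAP limit SN2' loss of the new allylic acetate and acyl migration from O8.

Step 22
Reactants: 28 TIPS ether
Product: 29 (1(10)E,4E,6R,7S,8S,9S)-9-acetoxy-15-hydroxy-8-[(2S)-2-methylbutanoyloxy]-14-oxogermacra-1(10),4,11(13)-trien-12,6-olide
Conditions: HF·pyridine, pyridine, THF, 0 °C to rt
Reagents that add atoms: none
Why: Buffered fluoride cleavage of the primary allylic silyl ether under non-basic conditions leaves the acetate, ester, enal and methylene lactone intact.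

## Compound list

1 | (4R)-2,2-dimethyl-1,3-dioxolane-4-carbaldehyde | O=C[C@H]1COC(C)(C)O1 | starting material
2 | (3E)-4-[(4S)-2,2-dimethyl-1,3-dioxolan-4-yl]but-3-en-2-one | CC(=O)/C=C/[C@H]1COC(C)(C)O1 | intermediate
3 | (2S,3E)-4-[(4S)-2,2-dimethyl-1,3-dioxolan-4-yl]but-3-en-2-ol | C[C@H](O)/C=C/[C@H]1COC(C)(C)O1 | intermediate
4 | (4S)-4-[(1E,3S)-3-(1-methoxyethenyloxy)but-1-enyl]-2,2-dimethyl-1,3-dioxolane (ketene acetal) | C=C(OC)O[C@@H](C)/C=C/[C@H]1COC(C)(C)O1 | intermediate
5 | methyl (3S,4E)-3-[(4S)-2,2-dimethyl-1,3-dioxolan-4-yl]hex-4-enoate | C/C=C/[C@H](CC(=O)OC)[C@H]1COC(C)(C)O1 | intermediate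
6 | methyl (3R)-3-[(4S)-2,2-dimethyl-1,3-dioxolan-4-yl]-4-oxobutanoate | O=C[C@H](CC(=O)OC)[C@H]1COC(C)(C)O1 | intermediate
7 | prop-2-yn-1-ol | C#CCO | starting material
8 | tri(propan-2-yl)(prop-2-yn-1-yloxy)silane | C#CCO[Si](C(C)C)(C(C)C)C(C)C | intermediate
9 | 1-methoxy-4-[(prop-2-yn-1-yloxy)methyl]benzene | C#CCOCc1ccc(OC)cc1 | intermediate
10 | 5-[(4-methoxyphenyl)methoxy]pent-3-yn-1-ol | OCCC#CCOCc1ccc(OC)cc1 | intermediate
11 | 1-[(5-iodopent-2-yn-1-yloxy)methyl]-4-methoxybenzene | ICCC#CCOCc1ccc(OC)cc1 | intermediate
12 | {5-[(4-methoxyphenyl)methoxy]pent-3-yn-1-yl}zinc iodide | I[Zn]CCC#CCOCc1ccc(OC)cc1 | intermediate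
13 | methyl (3S,4R,5E)-3-[(4S)-2,2-dimethyl-1,3-dioxolan-4-yl]-4-hydroxy-11-[(4-methoxyphenyl)methoxy]-6-{[tri(propan-2-yl)silyloxy]methyl}undec-5-en-9-ynoate | O[C@H](/C=C(/CO[Si](C(C)C)(C(C)C)C(C)C)CCC#CCOCc1ccc(OC)cc1)[C@H](CC(=O)OC)[C@H]1COC(C)(C)O1 | intermediate
14 | (4S,5R)-4-[(4S)-2,2-dimethyl-1,3-dioxolan-4-yl]-5-[(1E)-7-[(4-methoxyphenyl)methoxy]-2-{[tri(propan-2-yl)silyloxy]methyl}hept-1-en-5-yn-1-yl]oxolan-2-one | O=C1C[C@H]([C@H]2COC(C)(C)O2)[C@@H](/C=C(/CO[Si](C(C)C)(C(C)C)C(C)C)CCC#CCOCc2ccc(OC)cc2)O1 | intermediate
15 | 3-[(dimethylamino)methyl] derivative of 14 (Mannich base, both C11 epimers) | CN(C)CC1C(=O)O[C@H](/C=C(/CO[Si](C(C)C)(C(C)C)C(C)C)CCC#CCOCc2ccc(OC)cc2)[C@H]1[C@H]3COC(C)(C)O3 | intermediate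
16 | N-methyl quaternary ammonium iodide of 15 | C[N+](C)(C)CC1C(=O)O[C@H](/C=C(/CO[Si](C(C)C)(C(C)C)C(C)C)CCC#CCOCc2ccc(OC)cc2)[C@H]1[C@H]3COC(C)(C)O3.[I-] | intermediate
17 | (4S,5R)-4-[(4S)-2,2-dimethyl-1,3-dioxolan-4-yl]-5-[(1E)-7-[(4-methoxyphenyl)methoxy]-2-{[tri(propan-2-yl)silyloxy]methyl}hept-1-en-5-yn-1-yl]-3-methylideneoxolan-2-one | C=C1C(=O)O[C@H](/C=C(/CO[Si](C(C)C)(C(C)C)C(C)C)CCC#CCOCc2ccc(OC)cc2)[C@H]1[C@H]3COC(C)(C)O3 | intermediate
18 | (4R,5R)-4-[(1S)-1,2-dihydroxyethyl]-5-[(1E)-7-[(4-methoxyphenyl)methoxy]-2-{[tri(propan-2-yl)silyloxy]methyl}hept-1-en-5-yn-1-yl]-3-methylideneoxolan-2-one | C=C1C(=O)O[C@H](/C=C(/CO[Si](C(C)C)(C(C)C)C(C)C)CCC#CCOCc2ccc(OC)cc2)[C@H]1[C@H](O)CO | intermediate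
19 | (4R,5R)-4-[(1S)-1-hydroxy-2-(triethylsilyloxy)ethyl]-5-[(1E)-7-[(4-methoxyphenyl)methoxy]-2-{[tri(propan-2-yl)silyloxy]methyl}hept-1-en-5-yn-1-yl]-3-methylideneoxolan-2-one | C=C1C(=O)O[C@H](/C=C(/CO[Si](C(C)C)(C(C)C)C(C)C)CCC#CCOCc2ccc(OC)cc2)[C@H]1[C@H](O)CO[Si](CC)(CC)CC | intermediate
20 | (2S)-2-methylbutanoic acid | CC[C@H](C)C(=O)O | starting material
21 | (1S)-1-[(2R,3S)-2-[(1E)-7-[(4-methoxyphenyl)methoxy]-2-{[tri(propan-2-yl)silyloxy]methyl}hept-1-en-5-yn-1-yl]-4-methylidene-5-oxooxolan-3-yl]-2-(triethylsilyloxy)ethyl (2S)-2-methylbutanoate | C=C1C(=O)O[C@H](/C=C(/CO[Si](C(C)C)(C(C)C)C(C)C)CCC#CCOCc2ccc(OC)cc2)[C@H]1[C@@H](CO[Si](CC)(CC)CC)OC(=O)[C@@H](C)CC | intermediate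
22 | (1S)-1-[(2R,3S)-2-[(1E)-7-[(4-methoxyphenyl)methoxy]-2-{[tri(propan-2-yl)silyloxy]methyl}hept-1-en-5-yn-1-yl]-4-methylidene-5-oxooxolan-3-yl]-2-oxoethyl (2S)-2-methylbutanoate | C=C1C(=O)O[C@H](/C=C(/CO[Si](C(C)C)(C(C)C)C(C)C)CCC#CCOCc2ccc(OC)cc2)[C@H]1[C@@H](C=O)OC(=O)[C@@H](C)CC | intermediate
23 | (1S)-1-[(2R,3S)-2-[(1E)-7-hydroxy-2-{[tri(propan-2-yl)silyloxy]methyl}hept-1-en-5-yn-1-yl]-4-methylidene-5-oxooxolan-3-yl]-2-oxoethyl (2S)-2-methylbutanoate | C=C1C(=O)O[C@H](/C=C(/CO[Si](C(C)C)(C(C)C)C(C)C)CCC#CCO)[C@H]1[C@@H](C=O)OC(=O)[C@@H](C)CC | intermediate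
24 | (1S)-1-[(2R,3S)-2-[(1E,5Z)-7-hydroxy-6-(tributylstannyl)-2-{[tri(propan-2-yl)silyloxy]methyl}hepta-1,5-dien-1-yl]-4-methylidene-5-oxooxolan-3-yl]-2-oxoethyl (2S)-2-methylbutanoate | C=C1C(=O)O[C@H](/C=C(/CO[Si](C(C)C)(C(C)C)C(C)C)CC/C=C(/CO)[Sn](CCCC)(CCCC)CCCC)[C@H]1[C@@H](C=O)OC(=O)[C@@H](C)CC | intermediate
25 | (1S)-1-[(2R,3S)-2-[(1E,5Z)-7-hydroxy-6-iodo-2-{[tri(propan-2-yl)silyloxy]methyl}hepta-1,5-dien-1-yl]-4-methylidene-5-oxooxolan-3-yl]-2-oxoethyl (2S)-2-methylbutanoate | C=C1C(=O)O[C@H](/C=C(/CO[Si](C(C)C)(C(C)C)C(C)C)CC/C=C(/CO)I)[C@H]1[C@@H](C=O)OC(=O)[C@@H](C)CC | intermediate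
26 | (1(10)Z,4E,6R,7S,8S,9S)-9,14-dihydroxy-8-[(2S)-2-methylbutanoyloxy]-15-[tri(propan-2-yl)silyloxy]germacra-1(10),4,11(13)-trien-12,6-olide | C=C1C(=O)O[C@@H]2/C=C(/CO[Si](C(C)C)(C(C)C)C(C)C)CC/C=C(/CO)[C@H](O)[C@@H](OC(=O)[C@@H](C)CC)[C@@H]12 | intermediate
27 | (1(10)E,4E,6R,7S,8S,9S)-9-hydroxy-8-[(2S)-2-methylbutanoyloxy]-14-oxo-15-[tri(propan-2-yl)silyloxy]germacra-1(10),4,11(13)-trien-12,6-olide | C=C1C(=O)O[C@@H]2/C=C(/CO[Si](C(C)C)(C(C)C)C(C)C)CC/C=C(/C=O)[C@H](O)[C@@H](OC(=O)[C@@H](C)CC)[C@@H]12 | intermediate
28 | (1(10)E,4E,6R,7S,8S,9S)-9-acetoxy-8-[(2S)-2-methylbutanoyloxy]-14-oxo-15-[tri(propan-2-yl)silyloxy]germacra-1(10),4,11(13)-trien-12,6-olide | C=C1C(=O)O[C@@H]2/C=C(/CO[Si](C(C)C)(C(C)C)C(C)C)CC/C=C(/C=O)[C@H](OC(C)=O)[C@@H](OC(=O)[C@@H](C)CC)[C@@H]12 | intermediate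
29 | (1(10)E,4E,6R,7S,8S,9S)-9-acetoxy-15-hydroxy-8-[(2S)-2-methylbutanoyloxy]-14-oxogermacra-1(10),4,11(13)-trien-12,6-olide | C=C1C(=O)O[C@@H]2/C=C(/CO)CC/C=C(/C=O)[C@H](OC(C)=O)[C@@H](OC(=O)[C@@H](C)CC)[C@@H]12 | target

## Step count and least certain steps

Total: 22 steps. Longest linear sequence: 17 steps (1 to 29 through steps 1–4 and 10–22; the branch from 7 through steps 6–9 is equally long).

**Step 10 (key step).** The most likely failures are β-hydride transfer from the alkylnickel intermediate (giving the alkene without C3) and engagement of the internal alkyne of 12 by nickel. Both would erode the three-component product; facial selectivity at C6 is a smaller concern because two models agree. Fallback: the two bonds are made one after the other. Iodide 11 is converted into its Grignard reagent (Mg, Et2O) and then the alkylcopper (CuBr·SMe2, −40 °C), which adds syn across alkyne 8 (Normant carbocupration, copper on the terminal carbon). Iodine quench gives (E)-[2-(iodomethylidene)-7-[(4-methoxyphenyl)methoxy]hept-5-ynoxy]tri(propan-2-yl)silane F1, with iodine cis to C3. Nozaki–Hiyama–Kishi coupling of F1 with aldehyde 6 (CrCl2, NiCl2 cat., DMSO) forms C5–C6 with retention and comes back to the route at 13.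

**Step 19.** Poor or reversed facial selectivity at C9 is the main risk, because an open-chain α-acyloxy aldehyde would favour the 8,9-anti carbinol and only the ring conformation can overturn this; oligomerisation at insufficient dilution is the second risk. Fallback, setting out from 25: if the cyclisation delivers the 9-epi diol F2, its primary C14 hydroxyl is silylated (Et3SiCl, imidazole, −40 °C) to the 9-epi C14 triethylsilyl ether F3. Mitsunobu reaction with acetic acid (PPh3, DIAD) installs the acetate with inversion to give the 9-acetoxy C14 silyl ether F4. Brief HF·pyridine treatment at 0 °C removes the triethylsilyl group in the presence of TIPS to give the 9-acetoxy C14 alcohol F5, and MnO2 oxidation comes back to the route at 28.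

**Step 18.** Tin hydride may reduce the conjugated exocyclic methylene or the aldehyde in competition with the alkyne, because both are hydride acceptors once a ruthenium hydride is present. Fallback, setting out from 23: the same hydroxyl-directed trans-addition is run with a silane, which does not reduce acrylates or aldehydes (BnMe2SiH, [(C5Me5)RuCl]4), to give the (Z)-C10 benzyldimethylsilyl alkene F6. Electrophilic iododesilylation with retention (N-iodosuccinimide, (CF3)2CHOH, 0 °C) comes back to the route at 25.

**Step 20.** Over-oxidation of the secondary allylic C9 alcohol to the enone, or incomplete discrimination between the two allylic alcohols, would waste material. Fallback, setting out from 26: the primary C14 hydroxyl is silylated selectively (Et3SiCl, imidazole, −40 °C) to the C14 triethylsilyl ether F7, C9 is acetylated (Ac2O, pyridine) to give F4, the silyl group is removed (HF·pyridine, 0 °C) to give F5, and MnO2 oxidation of the now single free allylic alcohol comes back to the route at 28.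

## Further compounds

F1 | step 10 | (E)-[2-(iodomethylidene)-7-[(4-methoxyphenyl)methoxy]hept-5-ynoxy]tri(propan-2-yl)silane | I/C=C(/CO[Si](C(C)C)(C(C)C)C(C)C)CCC#CCOCc1ccc(OC)cc1
F2 | step 19 | (1(10)Z,4E,6R,7S,8S,9R)-9,14-dihydroxy-8-[(2S)-2-methylbutanoyloxy]-15-[tri(propan-2-yl)silyloxy]germacra-1(10),4,11(13)-trien-12,6-olide (9-epi diol) | C=C1C(=O)O[C@@H]2/C=C(/CO[Si](C(C)C)(C(C)C)C(C)C)CC/C=C(/CO)[C@@H](O)[C@@H](OC(=O)[C@@H](C)CC)[C@@H]12
F3 | step 19 | 14-O-triethylsilyl ether of 9-epi diol F2 | C=C1C(=O)O[C@@H]2/C=C(/CO[Si](C(C)C)(C(C)C)C(C)C)CC/C=C(/CO[Si](CC)(CC)CC)[C@@H](O)[C@@H](OC(=O)[C@@H](C)CC)[C@@H]12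
F4 | step 19 | (9S)-9-acetoxy-8-[(2S)-2-methylbutanoyloxy]-14-(triethylsilyloxy)-15-[tri(propan-2-yl)silyloxy]germacra-1(10),4,11(13)-trien-12,6-olide | C=C1C(=O)O[C@@H]2/C=C(/CO[Si](C(C)C)(C(C)C)C(C)C)CC/C=C(/CO[Si](CC)(CC)CC)[C@H](OC(C)=O)[C@@H](OC(=O)[C@@H](C)CC)[C@@H]12
F5 | step 19 | (9S)-9-acetoxy-14-hydroxy-8-[(2S)-2-methylbutanoyloxy]-15-[tri(propan-2-yl)silyloxy]germacra-1(10),4,11(13)-trien-12,6-olide | C=C1C(=O)O[C@@H]2/C=C(/CO[Si](C(C)C)(C(C)C)C(C)C)CC/C=C(/CO)[C@H](OC(C)=O)[C@@H](OC(=O)[C@@H](C)CC)[C@@H]12
F6 | step 18 | (Z)-C10 benzyldimethylsilyl alkene from 23 (silicon in place of iodine in 25) | C=C1C(=O)O[C@H](/C=C(/CO[Si](C(C)C)(C(C)C)C(C)C)CC/C=C(/CO)[Si](C)(C)Cc2ccccc2)[C@H]1[C@@H](C=O)OC(=O)[C@@H](C)CC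
F7 | step 20 | 14-O-triethylsilyl ether of diol 26 | C=C1C(=O)O[C@@H]2/C=C(/CO[Si](C(C)C)(C(C)C)C(C)C)CC/C=C(/CO[Si](CC)(CC)CC)[C@H](O)[C@@H](OC(=O)[C@@H](C)CC)[C@@H]12
A1 | alternative 1 | lactone-fused 4,9-epoxy-8-(tert-butyldimethylsilyloxy)decalin-5-one (epoxide configuration left open, both centres are lost) | C1C(=O)O[C@@H]2C(=O)C34CCCCC3(O4)[C@@H](O[Si](C)(C)C(C)(C)C)[C@@H]12
A2 | alternative 1 | trans-lactone-fused 8-(tert-butyldimethylsilyloxy)cyclodec-4-yn-9-one | C1C(=O)O[C@@H]2C#CCCCCC(=O)[C@@H](O[Si](C)(C)C(C)(C)C)[C@@H]12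
A3 | alternative 2 | C6-hydroxy C7-ethynyl macrocycle with C8 and C9 esters, C14 aldehyde and C15 TBDPS ether | O[C@@H]1/C=C(/CO[Si](c2ccccc2)(c2ccccc2)C(C)(C)C)CC/C=C(/C=O)[C@H](OC(C)=O)[C@@H](OC(=O)[C@@H](C)CC)[C@H]1C#C
A4 | alternative 2 | C15 O-TBDPS ether of the target | C=C1C(=O)O[C@@H]2/C=C(/CO[Si](c3ccccc3)(c3ccccc3)C(C)(C)C)CC/C=C(/C=O)[C@H](OC(C)=O)[C@@H](OC(=O)[C@@H](C)CC)[C@@H]12
A5 | alternative 3 | 13-membered α-allyloxy enone (C8–O–C13 ether, C9 ketone, C11=C7 acrylate) | COC(=O)/C1=C/[C@H](OCc2ccc(OC)cc2)/C=C(/CO[Si](C(C)C)(C(C)C)C(C)C)CC/C=C(/CO[Si](C)(C)C(C)(C)C)C(=O)COC1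
A6 | alternative 3 | ten-membered α-hydroxy enone carrying the C7 acrylate | C=C(C(=O)OC)[C@H]1[C@H](OCc2ccc(OC)cc2)/C=C(/CO[Si](C(C)C)(C(C)C)C(C)C)CC/C=C(/CO[Si](C)(C)C(C)(C)C)C(=O)[C@H]1O
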